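**Retrosynthetic overview**

- The 2-pyridone is unveiled last by removing three benzyl ethers from a 3-acyl-2,4-bis(benzyloxy)-5-arylpyridine. No ring is built: the pyridine and benzene rings are bought.
- C5–aryl bond: Suzuki coupling. C3–acyl bond: a 3-pyridyl Grignard reagent (iodine–magnesium exchange on a 3-iodo-5-bromopyridine) adds to (2S,4S,6E)-2,4-dimethyloct-6-enal, then the carbinol is oxidised.
- The E-alkene comes from Na/NH3 reduction of a 2-butynyl unit, installed by alkylating 1-propynyllithium with a primary iodide.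
- Both methyl stereocentres come from a lipase desymmetrisation of meso-2,4-dimethylpentane-1,5-diyl diacetate, made from meso-2,4-dimethylglutaric anhydride.
- Order: side chain (steps 1–10), pyridine (steps 11–12), union and endgame (steps 13–16).

Assumption: cis-2,4-dimethylglutaric anhydride is bought as the achiral meso compound, and the lipase shows its usual preference for the ester arm on the (S)-configured 2-methylalkyl carbon.

**Route**

Step 1
Reactants: 1 meso-2,4-dimethylglutaric anhydride
Product: 2 meso-(2R,4S)-2,4-dimethylpentane-1,5-diol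
Conditions: LiAlH4 (2.5 equiv), THF, 0 °C → reflux; H2O/aq. NaOH work-up
Reagents that add atoms: none
Why: Hydride reduction of both anhydride carbonyls does not touch the two α-carbons, so the cis (meso) relationship of the methyl groups is kept.

Step 2
Reactants: 2 meso-(2R,4S)-2,4-dimethylpentane-1,5-diol
Product: 3 meso-(2R,4S)-2,4-dimethylpentane-1,5-diyl diacetate
Conditions: Ac2O, pyridine, 4-(dimethylamino)pyridine (cat.), CH2Cl2, 0 °C → rt
Reagents that add atoms: acetic anhydride CC(=O)OC(C)=O
Why: Nucleophile-catalysed acyl transfer acetylates both primary alcohols and the product is still meso.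

Step 3
Reactants: 3 meso-(2R,4S)-2,4-dimethylpentane-1,5-diyl diacetate
Product: 4 (2S,4R)-5-acetoxy-2,4-dimethylpentan-1-ol
Conditions: Pseudomonas fluorescens lipase (Amano lipase AK), 0.1 M phosphate buffer pH 7.0 (10% acetone), 30 °C, stopped when 3 is consumed
Reagents that add atoms: none
Why: Enantiotopos-selective ester hydrolysis by a lipase (serine hydrolase, EC 3.1.1.3) cleaves only the acetate on the arm of the (S)-configured carbon, so this catalytic desymmetrisation fixes the absolute configuration of both stereocentres, and any over-hydrolysis to 2 mainly removes the minor enantiomer.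

Step 4
Reactants: 4 (2S,4R)-5-acetoxy-2,4-dimethylpentan-1-ol
Product: 5 (2R,4S)-5-[(tert-butyldimethylsilyl)oxy]-2,4-dimethylpentyl acetate
Conditions: TBSCl, imidazole, DMF, 0 °C → rt
Reagents that add atoms: tert-butyldimethylsilyl chloride CC(C)(C)[Si](C)(C)Cl
Why: Silylation of the free primary alcohol gives an ether that survives the acetylide and dissolving-metal steps.

Step 5
Reactants: 5 (2R,4S)-5-[(tert-butyldimethylsilyl)oxy]-2,4-dimethylpentyl acetate
Product: 6 (2R,4S)-5-[(tert-butyldimethylsilyl)oxy]-2,4-dimethylpentan-1-ol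
Conditions: K2CO3 (0.2 equiv), MeOH, 0 °C → rt
Reagents that add atoms: none
Why: Base-catalysed transesterification removes the acetate while the primary silyl ether stays in place, and the 1,5-spacing rules out the silyl migration that would erode the ee.

Step 6
Reactants: 6 (2R,4S)-5-[(tert-butyldimethylsilyl)oxy]-2,4-dimethylpentan-1-ol
Product: 7 tert-butyl{[(2S,4R)-5-iodo-2,4-dimethylpentyl]oxy}dimethylsilane
Conditions: I2, PPh3, imidazole, CH2Cl2, 0 °C → rt
Reagents that add atoms: iodine II
Why: Appel-type (Garegg–Samuelsson) iodination is an SN2 displacement at the primary carbon and leaves both stereocentres untouched.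

Step 7
Reactants: 7 tert-butyl{[(2S,4R)-5-iodo-2,4-dimethylpentyl]oxy}dimethylsilane; 8 1-propynyllithium
Product: 9 tert-butyl{[(2S,4R)-2,4-dimethyloct-6-yn-1-yl]oxy}dimethylsilane
Conditions: 8 (2 equiv), THF/DMPU 4:1, −20 °C → rt
Reagents that add atoms: none
Why: SN2 alkylation of a weakly basic alkynyllithium by a primary iodide in a dipolar cosolvent builds the C5–C6 bond with little elimination.

Step 8
Reactants: 9 tert-butyl{[(2S,4R)-2,4-dimethyloct-6-yn-1-yl]oxy}dimethylsilane
Product: 10 tert-butyl{[(2S,4S,6E)-2,4-dimethyloct-6-en-1-yl]oxy}dimethylsilane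
Conditions: Na, liquid NH3/THF, −78 → −33 °C; then solid NH4Cl
Reagents that add atoms: none
Why: Dissolving-metal reduction of an internal alkyne goes through the trans vinyl radical anion and gives the E-alkene only, with the alkyl silyl ether inert.

Step 9
Reactants: 10 tert-butyl{[(2S,4S,6E)-2,4-dimethyloct-6-en-1-yl]oxy}dimethylsilane
Product: 11 (2S,4S,6E)-2,4-dimethyloct-6-en-1-ol
Conditions: Bu4NF (1.0 M in THF), THF, 0 °C → rt
Reagents that add atoms: none
Why: Fluoride-driven desilylation frees the primary alcohol under conditions that touch neither the alkene nor the stereocentres.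

Step 10
Reactants: 11 (2S,4S,6E)-2,4-dimethyloct-6-en-1-ol
Product: 12 (2S,4S,6E)-2,4-dimethyloct-6-enal
Conditions: Dess–Martin periodinane (1.3 equiv), pyridine (3 equiv), CH2Cl2, 0 °C → rt; used at once
Reagents that add atoms: none
Why: Dess–Martin oxidation under buffered, non-basic conditions stops at the aldehyde and does not epimerise the α-methyl centre.

Step 11
Reactants: 13 5-bromo-2,4-dichloropyridine
Product: 15 2,4-bis(benzyloxy)-5-bromopyridine, via 4-(benzyloxy)-5-bromo-2-chloropyridine 14 (not isolated)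
Conditions: BnONa (1.0 M in BnOH, 2.5 equiv), DMF, 0 → 80 °C
Reagents that add atoms: sodium benzyloxide [Na+].[O-]Cc1ccccc1
Why: Two-fold SNAr replaces first the C4 chloride (para to nitrogen) and then the C2 chloride, while the C5 bromide is not activated and stays.

Step 12
Reactants: 15 2,4-bis(benzyloxy)-5-bromopyridine
Product: 16 2,4-bis(benzyloxy)-5-bromo-3-iodopyridine
Conditions: NIS (1.2 equiv), CF3CO2H (0.2 equiv), MeCN, rt, dark
Reagents that add atoms: N-iodosuccinimide O=C1CCC(=O)N1I
Why: Electrophilic aromatic iodination can only go to C3, the one free position activated by both alkoxy groups, since C6 is deactivated by the ring nitrogen.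

Step 13
Reactants: 16 2,4-bis(benzyloxy)-5-bromo-3-iodopyridine; 12 (2S,4S,6E)-2,4-dimethyloct-6-enal
Product: 18 (2S,4S,6E)-1-[2,4-bis(benzyloxy)-5-bromopyridin-3-yl]-2,4-dimethyloct-6-en-1-ol (both C1 epimers), via [2,4-bis(benzyloxy)-5-bromopyridin-3-yl]magnesium chloride 17 (not isolated)
Conditions: i-PrMgCl·LiCl (1.1 equiv), THF, −20 °C, 1 h; then 12 (0.8 equiv), −20 → 0 °C; aq. NH4Cl
Reagents that add atoms: none
Why: Iodine–magnesium exchange is much faster at C–I than at C–Br and the aryl Grignard reagent adds 1,2 to the aldehyde without epimerising C2; the new carbinol centre is formed unselectively and is removed by oxidation in step 15.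

Step 14
Reactants: 18 (2S,4S,6E)-1-[2,4-bis(benzyloxy)-5-bromopyridin-3-yl]-2,4-dimethyloct-6-en-1-ol; 19 4-(benzyloxy)phenylboronic acid
Product: 20 (2S,4S,6E)-1-{2,4-bis(benzyloxy)-5-[4-(benzyloxy)phenyl]pyridin-3-yl}-2,4-dimethyloct-6-en-1-ol (both C1 epimers)
Conditions: 19 (1.5 equiv), PdCl2(dppf) (5 mol %; dppf = 1,1'-bis(diphenylphosphino)ferrocene), K2CO3 (3 equiv), 1,4-dioxane/H2O 4:1, 85 °C
Reagents that add atoms: none
Why: Suzuki–Miyaura coupling at the remaining C5 bromide tolerates the free alcohol and the isolated alkene, and doing it before the oxidation keeps the base-sensitive α-methyl ketone away from hot aqueous carbonate.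

Step 15
Reactants: 20 (2S,4S,6E)-1-{2,4-bis(benzyloxy)-5-[4-(benzyloxy)phenyl]pyridin-3-yl}-2,4-dimethyloct-6-en-1-ol
Product: 21 (2S,4S,6E)-1-{2,4-bis(benzyloxy)-5-[4-(benzyloxy)phenyl]pyridin-3-yl}-2,4-dimethyloct-6-en-1-one
Conditions: Dess–Martin periodinane (1.5 equiv), CH2Cl2, 0 °C → rt
Reagents that add atoms: none
Why: Dess–Martin oxidation turns the hindered carbinol into the aryl ketone under neutral conditions, which removes the undefined centre and leaves C2 and the alkene alone.

Step 16
Reactants: 21 (2S,4S,6E)-1-{2,4-bis(benzyloxy)-5-[4-(benzyloxy)phenyl]pyridin-3-yl}-2,4-dimethyloct-6-en-1-one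
Product: 22 tolypyridone C, 3-[(2S,4S,6E)-2,4-dimethyloct-6-enoyl]-4-hydroxy-5-(4-hydroxyphenyl)pyridin-2(1H)-one
Conditions: BCl3 (1.0 M in CH2Cl2, 8 equiv), C6HMe5 (10 equiv), CH2Cl2, −78 °C, 1 h; MeOH quench at −78 °C
Reagents that add atoms: none
Why: Lewis-acid debenzylation with pentamethylbenzene as cation scavenger cleaves all three benzyl ethers at −78 °C, the 2-benzyloxypyridine collapsing to the 2-pyridone, without reducing the alkene (as hydrogenolysis would) or epimerising the α-methyl ketone.

**Compound list**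

1 | meso-2,4-dimethylglutaric anhydride, (3R,5S)-3,5-dimethyloxane-2,6-dione | O=C1[C@H](C)C[C@H](C)C(=O)O1 | starting material
2 | meso-(2R,4S)-2,4-dimethylpentane-1,5-diol | OC[C@H](C)C[C@H](C)CO | intermediate
3 | meso-(2R,4S)-2,4-dimethylpentane-1,5-diyl diacetate | CC(=O)OC[C@H](C)C[C@H](C)COC(C)=O | intermediate
4 | (2S,4R)-5-acetoxy-2,4-dimethylpentan-1-ol | CC(=O)OC[C@H](C)C[C@H](C)CO | intermediate
5 | (2R,4S)-5-[(tert-butyldimethylsilyl)oxy]-2,4-dimethylpentyl acetate | CC(=O)OC[C@H](C)C[C@H](C)CO[Si](C)(C)C(C)(C)C | intermediate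
6 | (2R,4S)-5-[(tert-butyldimethylsilyl)oxy]-2,4-dimethylpentan-1-ol | OC[C@H](C)C[C@H](C)CO[Si](C)(C)C(C)(C)C | intermediate
7 | tert-butyl{[(2S,4R)-5-iodo-2,4-dimethylpentyl]oxy}dimethylsilane | IC[C@H](C)C[C@H](C)CO[Si](C)(C)C(C)(C)C | intermediate
8 | 1-propynyllithium | [Li]C#CC | starting material
9 | tert-butyl{[(2S,4R)-2,4-dimethyloct-6-yn-1-yl]oxy}dimethylsilane | CC#CC[C@H](C)C[C@H](C)CO[Si](C)(C)C(C)(C)C | intermediate
10 | tert-butyl{[(2S,4S,6E)-2,4-dimethyloct-6-en-1-yl]oxy}dimethylsilane | C/C=C/C[C@H](C)C[C@H](C)CO[Si](C)(C)C(C)(C)C | intermediate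
11 | (2S,4S,6E)-2,4-dimethyloct-6-en-1-ol | C/C=C/C[C@H](C)C[C@H](C)CO | intermediate
12 | (2S,4S,6E)-2,4-dimethyloct-6-enal | C/C=C/C[C@H](C)C[C@H](C)C=O | intermediate
13 | 5-bromo-2,4-dichloropyridine | Clc1cc(Cl)c(Br)cn1 | starting material
14 | 4-(benzyloxy)-5-bromo-2-chloropyridine (formed in the flask) | Clc1cc(OCc2ccccc2)c(Br)cn1 | intermediate
15 | 2,4-bis(benzyloxy)-5-bromopyridine | Brc1cnc(OCc2ccccc2)cc1OCc1ccccc1 | intermediate
16 | 2,4-bis(benzyloxy)-5-bromo-3-iodopyridine | Brc1cnc(OCc2ccccc2)c(I)c1OCc1ccccc1 | intermediate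
17 | [2,4-bis(benzyloxy)-5-bromopyridin-3-yl]magnesium chloride (formed in the flask) | Brc1cnc(OCc2ccccc2)c([Mg]Cl)c1OCc1ccccc1 | intermediate
18 | (2S,4S,6E)-1-[2,4-bis(benzyloxy)-5-bromopyridin-3-yl]-2,4-dimethyloct-6-en-1-ol, both C1 epimers | C/C=C/C[C@H](C)C[C@H](C)C(O)c1c(OCc2ccccc2)ncc(Br)c1OCc1ccccc1 | intermediate
19 | 4-(benzyloxy)phenylboronic acid | OB(O)c1ccc(OCc2ccccc2)cc1 | starting material
20 | (2S,4S,6E)-1-{2,4-bis(benzyloxy)-5-[4-(benzyloxy)phenyl]pyridin-3-yl}-2,4-dimethyloct-6-en-1-ol, both C1 epimers | C/C=C/C[C@H](C)C[C@H](C)C(O)c1c(OCc2ccccc2)ncc(-c2ccc(OCc3ccccc3)cc2)c1OCc1ccccc1 | intermediate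
21 | (2S,4S,6E)-1-{2,4-bis(benzyloxy)-5-[4-(benzyloxy)phenyl]pyridin-3-yl}-2,4-dimethyloct-6-en-1-one | C/C=C/C[C@H](C)C[C@H](C)C(=O)c1c(OCc2ccccc2)ncc(-c2ccc(OCc3ccccc3)cc2)c1OCc1ccccc1 | intermediate
22 | tolypyridone C, 3-[(2S,4S,6E)-2,4-dimethyloct-6-enoyl]-4-hydroxy-5-(4-hydroxyphenyl)pyridin-2(1H)-one | C/C=C/C[C@H](C)C[C@H](C)C(=O)c1c(O)c(-c2ccc(O)cc2)c[nH]c1=O | target

**Step count and risks**

Total step count: 16. Longest linear sequence: 14 steps (steps 1–10, then 13–16); the pyridine branch (steps 11–12) joins at step 13.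

The three steps most likely to fail:

Step 7 (SN2 of the β-branched iodide may be slow or give elimination). The fallback sets out from 7 and replaces the acetylide alkylation and alkyne reduction by an sp3–sp2 cross-coupling. Zinc insertion into 7 (Zn dust, LiCl, THF, 40 °C) gives {(2R,4S)-5-[(tert-butyldimethylsilyl)oxy]-2,4-dimethylpentyl}(iodo)zinc F1. A Negishi coupling of this with isomerically pure (E)-1-bromoprop-1-ene (Pd(PPh3)4, 5 mol %, THF, 50 °C) proceeds with retention of the alkene geometry and comes back to the route at 10, so that 9 and step 8 are bypassed.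

Step 12 (iodination at the crowded C3 may stall, or the acid may attack the benzyl ethers). The fallback sets out from 13 and puts the iodine in by directed metalation before the benzyl ethers are present. Deprotonation between the two chlorines (LiN(i-Pr)2, THF, −78 °C, short contact time) gives (5-bromo-2,4-dichloropyridin-3-yl)lithium F2, which is quenched with I2 to 5-bromo-2,4-dichloro-3-iodopyridine F3. Two-fold SNAr with BnONa (DMF, 0 → 60 °C) then comes back to the route at 16, so that 15 is bypassed.

Step 13 (the exchange on the electron-rich iodide may be incomplete, or the hindered aryl Grignard reagent may enolise 12 instead of adding). The fallback sets out from 16 and 12 and uses a Nozaki–Hiyama–Kishi coupling in one flask (CrCl2, 4 equiv, NiCl2, 2 mol %, DMF, rt). Nickel inserts only into the C–I bond, and transmetalation gives the non-basic [2,4-bis(benzyloxy)-5-bromopyridin-3-yl]chromium dichloride F4. This adds to the aldehyde without epimerisation and comes back to the route at 18.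

**Further compounds**

F1 | step 7 | {(2R,4S)-5-[(tert-butyldimethylsilyl)oxy]-2,4-dimethylpentyl}(iodo)zinc | I[Zn]C[C@H](C)C[C@H](C)CO[Si](C)(C)C(C)(C)C
F2 | step 12 | (5-bromo-2,4-dichloropyridin-3-yl)lithium | [Li]c1c(Cl)ncc(Br)c1Cl
F3 | step 12 | 5-bromo-2,4-dichloro-3-iodopyridine | Clc1ncc(Br)c(Cl)c1I
F4 | step 13 | [2,4-bis(benzyloxy)-5-bromopyridin-3-yl]chromium dichloride | Cl[Cr](Cl)c1c(OCc2ccccc2)ncc(Br)c1OCc1ccccc1
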